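## Retrosynthetic overview

1. The target is (13E)-15-isobutyryloxylabda-7,13-dien-17-oic acid. The C17 acid is traced back to a C17 silyloxymethyl group on C8 with the ring B alkene at C6=C7; the alkene is moved into conjugation late, which erases C8. The side chain is cut at C12–C13 (B-alkyl Suzuki coupling of a C11=C12 vinyl group with an (E)-C4 enol triflate) and at C11=C12 (methylenation of a C11 aldehyde).
2. The route rests on one feature: the trans-decalin carries the contiguous centres C5, C10 (quaternary, bearing C20) and C9, and its ring B alkene lies one position away from a cyclohexene retron. C9=C10 is then an enal dienophile (C11 formyl), C5–C8 a diene, and C1–C4 the tether between them.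
3. Key disconnection: C5–C10 and C8–C9 by a type 1 intramolecular Diels–Alder reaction of an acyclic (2E,8E,10E)-trienal under a chiral cationic oxazaborolidine. Rings A and B form together in that step; no ring is made before or after it.
4. The trienal comes from 2,2-dimethylpent-4-enal: a phosphonocrotonate olefination builds the diene, and hydroboration/Suzuki coupling with ethyl (E)-3-triflyloxybut-2-enoate installs the 3-methyl enal with defined E geometry. The same triflate later delivers C13–C16.

Key step: step 8

Remark on numbering: labdane numbering is used for all bicyclic compounds (decalin C1–C10, C17 on C8, C18/C19 on C4, C20 on C10, side chain C11–C16 from C9).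

Assumption: the sense of induction in step 8 is taken from the accepted formyl C–H···O binding model of N-protonated oxazaborolidines, which for the (R)-catalyst leaves the C9-Si/C10-Re face of the enal open; the enantiomeric catalyst is equally accessible should the sense have to be reversed.

## Route

Step 1
Reactants: 1 ethyl acetoacetate
Product: 2 ethyl (E)-3-{[(trifluoromethyl)sulfonyl]oxy}but-2-enoate
Conditions: Tf2O, aq (CH3)4NOH, hexane, 5–10 °C
Reagents that add atoms: triflic anhydride, O=S(=O)(OS(=O)(=O)C(F)(F)F)C(F)(F)F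
Why: Stereoselective enol triflation of a β-keto ester; with the non-chelating tetramethylammonium counter-ion the enolate should be trapped in its extended form, placing the triflate trans to the ester, which later fixes the C9=C10 and C13=C14 geometries.

Step 2
Reactants: 3 2,2-dimethylpent-4-enal; 4 triethyl 4-phosphonocrotonate
Product: 5 ethyl (2E,4E)-6,6-dimethylnona-2,4,8-trienoate
Conditions: LiN(SiMe3)2, THF, −78 → 0 °C
Reagents that add atoms: none
Why: Vinylogous Horner–Wadsworth–Emmons olefination of a non-enolisable neopentyl aldehyde, in which the stabilised phosphonate anion should give the (2E,4E)-dienoate.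

Step 3
Reactants: 5 ethyl (2E,4E)-6,6-dimethylnona-2,4,8-trienoate
Product: 6 (2E,4E)-6,6-dimethylnona-2,4,8-trien-1-ol
Conditions: i-Bu2AlH, CH2Cl2, −78 °C; aq potassium sodium tartrate
Reagents that add atoms: none
Why: 1,2-Reduction of a conjugated ester by i-Bu2AlH should give the dienyl alcohol without touching any alkene.

Step 4
Reactants: 6 (2E,4E)-6,6-dimethylnona-2,4,8-trien-1-ol
Product: 7 tert-butyl{[(2E,4E)-6,6-dimethylnona-2,4,8-trien-1-yl]oxy}dimethylsilane
Conditions: TBSCl, imidazole, CH2Cl2, 0 °C → rt
Reagents that add atoms: tert-butyldimethylsilyl chloride, CC(C)(C)[Si](C)(C)Cl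
Why: Standard imidazole-mediated silylation of a primary alcohol, giving an ether that survives the borane, hydride and Lewis acid steps ahead.

Step 5
Reactants: 7 tert-butyl{[(2E,4E)-6,6-dimethylnona-2,4,8-trien-1-yl]oxy}dimethylsilane; 2 ethyl (E)-3-{[(trifluoromethyl)sulfonyl]oxy}but-2-enoate
Product: 9 ethyl (2E,8E,10E)-12-(tert-butyldimethylsilyloxy)-3,7,7-trimethyldodeca-2,8,10-trienoate, via B-alkyl-9-BBN adduct 8 (not isolated)
Conditions: 9-BBN, THF, 0 °C → rt; then 2, PdCl2(dppf) (5 mol%), aq K3PO4, THF–DMF, rt → 45 °C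
Reagents that add atoms: 9-BBN, B1C2CCCC1CCC2 (its boron is carried only by intermediate 8 and leaves again in the coupling)
Why: Hydroboration/B-alkyl Suzuki–Miyaura coupling; 9-BBN should select the monosubstituted terminal alkene over the internal conjugated diene, and the primary alkylborane should couple with the vinyl triflate with retention, so that C20 and the future C11 carbonyl are cis on C10=C9.

Step 6
Reactants: 9 ethyl (2E,8E,10E)-12-(tert-butyldimethylsilyloxy)-3,7,7-trimethyldodeca-2,8,10-trienoate
Product: 10 (2E,8E,10E)-12-(tert-butyldimethylsilyloxy)-3,7,7-trimethyldodeca-2,8,10-trien-1-ol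
Conditions: i-Bu2AlH, CH2Cl2, −78 °C; aq potassium sodium tartrate
Reagents that add atoms: none
Why: 1,2-Reduction of the enoate by i-Bu2AlH should give the allylic alcohol and leave the silyl ether and the diene intact.

Step 7
Reactants: 10 (2E,8E,10E)-12-(tert-butyldimethylsilyloxy)-3,7,7-trimethyldodeca-2,8,10-trien-1-ol
Product: 11 (2E,8E,10E)-12-(tert-butyldimethylsilyloxy)-3,7,7-trimethyldodeca-2,8,10-trienal
Conditions: MnO2 (excess), CH2Cl2, rt
Reagents that add atoms: none
Why: Allylic oxidation with MnO2 is neutral and selective and should give the 3-methyl enal without E/Z isomerisation.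

Step 8
Reactants: 11 (2E,8E,10E)-12-(tert-butyldimethylsilyloxy)-3,7,7-trimethyldodeca-2,8,10-trienal
Product: 12 (1S,2S,4aS,8aS)-2-[(tert-butyldimethylsilyloxy)methyl]-5,5,8a-trimethyl-1,2,4a,5,6,7,8,8a-octahydronaphthalene-1-carbaldehyde
Conditions: (R)-3,3-diphenyl-1-(o-tolyl)tetrahydro-1H,3H-pyrrolo[1,2-c][1,3,2]oxazaborole (20 mol%), (CF3SO2)2NH (18 mol%), CH2Cl2, −78 → −20 °C
Reagents that add atoms: none
Why: The N-protonated oxazaborolidine binds the C11 formyl group (B–O coordination plus a formyl C–H···O contact), lowers the enal LUMO and lets the (E,E)-diene C5–C8 add to the C9=C10 dienophile in a concerted, asynchronous, normal-demand [4+2] cycloaddition that forms C8–C9 and C5–C10; the closest known reaction type is the enantioselective, chiral-acid-catalysed intramolecular Diels–Alder reaction of (2E,8E,10E)-undeca-2,8,10-trienals to trans-fused octalin carbaldehydes. Ring B closes as the new cyclohexene of the cycloaddition, and ring A closes at the same moment through the four-carbon tether C1–C4 (type 1, 1,7,9-decatriene mode, chair-like tether, helped by the gem-dimethyl group at C4). The E geometry of the enal places C20 and C11 cis (C10 relative to C9), the E,E geometry of the diene combined with the formyl-endo approach places C17 on C8 cis to C11, and the anti position of the tether in that same transition state gives the trans ring fusion at C5. The absolute configuration comes from the catalyst, whose phenyl group cis to the bound enal should cover the C9-Re face so that the diene adds to the C9-Si/C10-Re face. The step needs endo and enantiofacial selectivity and enough reactivity from a β,β-disubstituted enal, and the fixed E,E,E geometry of 11 translates the single face choice into all four centres. A Lewis acid is preferred to a secondary-amine catalyst because an iminium ion of this enal can lose its E geometry through the dienamine, and the developing syn-diaxial contact between C20 and the axial C4 methyl is the main cost of the trans-fused transition state.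

Step 9
Reactants: 12 (1S,2S,4aS,8aS)-2-[(tert-butyldimethylsilyloxy)methyl]-5,5,8a-trimethyl-1,2,4a,5,6,7,8,8a-octahydronaphthalene-1-carbaldehyde
Product: 13 17-(tert-butyldimethylsilyloxy)-13,14,15,16-tetranorlabda-6,11-diene
Conditions: Ph3PCH3Br, KN(SiMe3)2, THF, −78 → 0 °C
Reagents that add atoms: methyltriphenylphosphonium bromide, C[P+](c1ccccc1)(c1ccccc1)c1ccccc1.[Br-]
Why: Wittig methylenation with the non-stabilised ylide is fast at low temperature even on a hindered aldehyde, which should limit base-induced epimerisation at C9.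

Step 10
Reactants: 13 17-(tert-butyldimethylsilyloxy)-13,14,15,16-tetranorlabda-6,11-diene; 2 ethyl (E)-3-{[(trifluoromethyl)sulfonyl]oxy}but-2-enoate
Product: 15 ethyl (13E)-17-(tert-butyldimethylsilyloxy)labda-6,13-dien-15-oate, via C12-borane adduct 14 (not isolated)
Conditions: 9-BBN, THF, 0 °C → rt; then 2, PdCl2(dppf) (5 mol%), aq K3PO4, THF–DMF, rt → 45 °C
Reagents that add atoms: 9-BBN, B1C2CCCC1CCC2 (its boron is carried only by intermediate 14 and leaves again in the coupling)
Why: Hydroboration/B-alkyl Suzuki–Miyaura coupling; 9-BBN should react with the vinyl group far faster than with the cis-disubstituted ring alkene C6=C7, and coupling with retention attaches C13–C16 with the 13E geometry.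

Step 11
Reactants: 15 ethyl (13E)-17-(tert-butyldimethylsilyloxy)labda-6,13-dien-15-oate
Product: 16 (13E)-17-(tert-butyldimethylsilyloxy)labda-6,13-dien-15-ol
Conditions: i-Bu2AlH, CH2Cl2, −78 °C; aq potassium sodium tartrate
Reagents that add atoms: none
Why: 1,2-Reduction of the conjugated ester by i-Bu2AlH should give the allylic alcohol while the silyl ether and both alkenes stay untouched.

Step 12
Reactants: 16 (13E)-17-(tert-butyldimethylsilyloxy)labda-6,13-dien-15-ol
Product: 17 (13E)-17-(tert-butyldimethylsilyloxy)labda-6,13-dien-15-yl 2-methylpropanoate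
Conditions: i-PrCOCl, pyridine, DMAP (cat.), CH2Cl2, 0 °C
Reagents that add atoms: isobutyryl chloride, CC(C)C(Cl)=O
Why: DMAP-catalysed acylation of the only free (primary allylic) alcohol with an acid chloride.

Step 13
Reactants: 17 (13E)-17-(tert-butyldimethylsilyloxy)labda-6,13-dien-15-yl 2-methylpropanoate
Product: 18 (13E)-17-hydroxylabda-6,13-dien-15-yl 2-methylpropanoate
Conditions: HF·pyridine, pyridine, THF, 0 °C → rt
Reagents that add atoms: none
Why: Fluoride-driven cleavage of the Si–O bond under buffered, non-basic conditions should free the C17 alcohol without acyl migration or loss of the allylic isobutyrate.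

Step 14
Reactants: 18 (13E)-17-hydroxylabda-6,13-dien-15-yl 2-methylpropanoate
Product: 20 (13E)-17-oxolabda-7,13-dien-15-yl 2-methylpropanoate, via β,γ-unsaturated aldehyde 19 (not isolated)
Conditions: Dess–Martin periodinane, pyridine, CH2Cl2, 0 °C → rt; then DBU (3 equiv), rt
Reagents that add atoms: none
Why: Dess–Martin oxidation gives the β,γ-unsaturated aldehyde, whose doubly activated C8–H is removed by DBU, and γ-protonation of the dienolate at C6 moves the alkene to C7=C8 (the conjugated, thermodynamically favoured isomer), erasing C8 while C9, which is not acidified, keeps its configuration.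

Step 15
Reactants: 20 (13E)-17-oxolabda-7,13-dien-15-yl 2-methylpropanoate
Product: 21 (13E)-15-(2-methylpropanoyloxy)labda-7,13-dien-17-oic acid
Conditions: NaClO2, NaH2PO4, 2-methylbut-2-ene, t-BuOH–H2O, 0 °C → rt
Reagents that add atoms: sodium chlorite, [Na+].[O-]Cl=O
Why: Pinnick oxidation converts the conjugated aldehyde into the acid, with 2-methylbut-2-ene scavenging hypochlorous acid so that the trisubstituted alkenes and the ester are not attacked.

## Compound list

1 | ethyl acetoacetate | CCOC(=O)CC(C)=O | starting material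
2 | ethyl (E)-3-{[(trifluoromethyl)sulfonyl]oxy}but-2-enoate | CCOC(=O)/C=C(\C)OS(=O)(=O)C(F)(F)F | intermediate
3 | 2,2-dimethylpent-4-enal | C=CCC(C)(C)C=O | starting material
4 | triethyl 4-phosphonocrotonate | CCOC(=O)/C=C/CP(=O)(OCC)OCC | starting material
5 | ethyl (2E,4E)-6,6-dimethylnona-2,4,8-trienoate | CCOC(=O)/C=C/C=C/C(C)(C)CC=C | intermediate
6 | (2E,4E)-6,6-dimethylnona-2,4,8-trien-1-ol | OC/C=C/C=C/C(C)(C)CC=C | intermediate
7 | tert-butyl{[(2E,4E)-6,6-dimethylnona-2,4,8-trien-1-yl]oxy}dimethylsilane | C=CCC(C)(C)/C=C/C=C/CO[Si](C)(C)C(C)(C)C | intermediate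
8 | 9-[(5E,7E)-9-(tert-butyldimethylsilyloxy)-4,4-dimethylnona-5,7-dien-1-yl]-9-borabicyclo[3.3.1]nonane | CC(C)(CCCB1C2CCCC1CCC2)/C=C/C=C/CO[Si](C)(C)C(C)(C)C | intermediate (not isolated)
9 | ethyl (2E,8E,10E)-12-(tert-butyldimethylsilyloxy)-3,7,7-trimethyldodeca-2,8,10-trienoate | CCOC(=O)/C=C(\C)CCCC(C)(C)/C=C/C=C/CO[Si](C)(C)C(C)(C)C | intermediate
10 | (2E,8E,10E)-12-(tert-butyldimethylsilyloxy)-3,7,7-trimethyldodeca-2,8,10-trien-1-ol | OC/C=C(\C)CCCC(C)(C)/C=C/C=C/CO[Si](C)(C)C(C)(C)C | intermediate
11 | (2E,8E,10E)-12-(tert-butyldimethylsilyloxy)-3,7,7-trimethyldodeca-2,8,10-trienal | O=C/C=C(\C)CCCC(C)(C)/C=C/C=C/CO[Si](C)(C)C(C)(C)C | intermediate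
12 | (1S,2S,4aS,8aS)-2-[(tert-butyldimethylsilyloxy)methyl]-5,5,8a-trimethyl-1,2,4a,5,6,7,8,8a-octahydronaphthalene-1-carbaldehyde (17-silyloxydrim-6-en-11-al; 5α-H, 8α-H, 9α-H, 10β-CH3) | O=C[C@H]1[C@@H](CO[Si](C)(C)C(C)(C)C)C=C[C@H]2C(C)(C)CCC[C@]12C | intermediate
13 | 17-(tert-butyldimethylsilyloxy)-13,14,15,16-tetranorlabda-6,11-diene (9β-vinyl; 5α-H, 8α-H, 9α-H, 10β-CH3) | C=C[C@H]1[C@@H](CO[Si](C)(C)C(C)(C)C)C=C[C@H]2C(C)(C)CCC[C@]12C | intermediate
14 | 9-[17-(tert-butyldimethylsilyloxy)-13,14,15,16-tetranorlabd-6-en-12-yl]-9-borabicyclo[3.3.1]nonane (ring configuration as in 13) | C(C[C@H]1[C@@H](CO[Si](C)(C)C(C)(C)C)C=C[C@H]2C(C)(C)CCC[C@]12C)B3C4CCCC3CCC4 | intermediate (not isolated)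
15 | ethyl (13E)-17-(tert-butyldimethylsilyloxy)labda-6,13-dien-15-oate (5α-H, 8α-H, 9α-H, 10β-CH3) | CCOC(=O)/C=C(\C)CC[C@H]1[C@@H](CO[Si](C)(C)C(C)(C)C)C=C[C@H]2C(C)(C)CCC[C@]12C | intermediate
16 | (13E)-17-(tert-butyldimethylsilyloxy)labda-6,13-dien-15-ol (5α-H, 8α-H, 9α-H, 10β-CH3) | OC/C=C(\C)CC[C@H]1[C@@H](CO[Si](C)(C)C(C)(C)C)C=C[C@H]2C(C)(C)CCC[C@]12C | intermediate
17 | (13E)-17-(tert-butyldimethylsilyloxy)labda-6,13-dien-15-yl 2-methylpropanoate (5α-H, 8α-H, 9α-H, 10β-CH3) | CC(C)C(=O)OC/C=C(\C)CC[C@H]1[C@@H](CO[Si](C)(C)C(C)(C)C)C=C[C@H]2C(C)(C)CCC[C@]12C | intermediate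
18 | (13E)-17-hydroxylabda-6,13-dien-15-yl 2-methylpropanoate (5α-H, 8α-H, 9α-H, 10β-CH3) | CC(C)C(=O)OC/C=C(\C)CC[C@H]1[C@@H](CO)C=C[C@H]2C(C)(C)CCC[C@]12C | intermediate
19 | (13E)-17-oxolabda-6,13-dien-15-yl 2-methylpropanoate (5α-H, 8α-H, 9α-H, 10β-CH3) | CC(C)C(=O)OC/C=C(\C)CC[C@H]1[C@@H](C=O)C=C[C@H]2C(C)(C)CCC[C@]12C | intermediate (not isolated)
20 | (13E)-17-oxolabda-7,13-dien-15-yl 2-methylpropanoate (5α-H, 9α-H, 10β-CH3) | CC(C)C(=O)OC/C=C(\C)CC[C@H]1C(C=O)=CC[C@H]2C(C)(C)CCC[C@]12C | intermediate
21 | (13E)-15-(2-methylpropanoyloxy)labda-7,13-dien-17-oic acid; (1R,4aS,8aS)-1-[(3E)-3-methyl-5-(2-methylpropanoyloxy)pent-3-en-1-yl]-5,5,8a-trimethyl-1,4,4a,5,6,7,8,8a-octahydronaphthalene-2-carboxylic acid | C/C(=C\COC(=O)C(C)C)CC[C@H]1C(C(=O)O)=CC[C@H]2C(C)(C)CCC[C@]12C | target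

## Step count and risks

Total step count: 15. Longest linear sequence: 14 steps (steps 2–15, from 2,2-dimethylpent-4-enal 3); step 1 prepares the coupling partner 2 that is used in steps 5 and 10.

**Step 8 (the cycloaddition).** The β,β-disubstituted enal may react so slowly that Lewis-acid-induced ionisation of the dienylic silyl ether or oligomerisation of the diene overtakes ring closure. The syn-diaxial contact building up between C20 and the axial C4 methyl may erode the preference for the formyl-endo, trans-fused transition state. The catalyst may also discriminate the two enal faces poorly. The fallback gives up catalytic enantiocontrol and sets out from 11. Stoichiometric Me2AlCl in CH2Cl2 (−78 → −20 °C), a stronger activator for trienals of this kind, should give the racemic cycloadduct F1. NaBH4 in MeOH reduces it to the racemic C11 alcohol F2. Esterification with (S)-2-methoxy-2-phenylacetic acid (DCC, DMAP) gives two diastereomeric esters, from which the (S)-O-methylmandelate of the (5S,8S,9S,10S) alcohol F3 is separated by chromatography from the diastereomeric (S)-O-methylmandelate of the enantiomeric alcohol F4. Hydrolysis of F3 with LiOH in THF–H2O frees the resolved C11 alcohol F5, and Dess–Martin oxidation returns the route to 12.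

**Step 10 (side-chain coupling).** The vinyl group sits between C8 and the quaternary C10, so hydroboration may be incomplete, or with excess borane may begin to touch C6=C7. Transmetalation of the borane may be slow, and the triflate may be lost by base-induced elimination before it couples. The fallback replaces the cross-coupling by carbonyl olefinations and sets out from 12, bypassing steps 9 and 10. Wittig reaction with 1-(triphenylphosphoranylidene)propan-2-one in toluene at 90 °C gives the (11E)-enone F6. Conjugate reduction with [(Ph3P)CuH]6 gives the methyl ketone F7, leaving the ring alkene alone. Horner–Wadsworth–Emmons reaction with triethyl phosphonoacetate and NaH then gives the enoate, whose 13E isomer is separated from the minor 13Z isomer by chromatography, and the route is rejoined at 15.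

**Step 5 (first coupling, which fixes the enal geometry).** Isomerisation at the β-palladated enoate stage or incomplete E selectivity carried over from step 1 may leak Z isomer into the enoate, and the triflate may eliminate under the basic conditions. A geometrically impure dienophile would surface after step 8 as the C10 epimer. The fallback sets the trisubstituted alkene by carbometalation and sets out from 7. Hydroboration with 9-BBN followed by NaOH/H2O2 gives (5E,7E)-9-(tert-butyldimethylsilyloxy)-4,4-dimethylnona-5,7-dien-1-ol F8. I2, PPh3 and imidazole convert it into the primary iodide F9. Displacement with LiC≡CH·H2NCH2CH2NH2 in DMSO gives the terminal alkyne F10. Zirconium-catalysed carboalumination (AlMe3, Cp2ZrCl2 cat., CH2Cl2), followed by n-BuLi and paraformaldehyde, adds methyl and hydroxymethyl syn across the alkyne and rejoins the route at 10, so that step 6 is no longer needed.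

## Further compounds

F1 | step 8 | racemic 12 (both enantiomers of the cycloadduct) | O=C[C@H]1[C@@H](CO[Si](C)(C)C(C)(C)C)C=C[C@H]2C(C)(C)CCC[C@]12C.O=C[C@@H]1[C@H](CO[Si](C)(C)C(C)(C)C)C=C[C@@H]2C(C)(C)CCC[C@@]12C
F2 | step 8 | racemic 17-(tert-butyldimethylsilyloxy)drim-6-en-11-ol (both enantiomers) | OC[C@H]1[C@@H](CO[Si](C)(C)C(C)(C)C)C=C[C@H]2C(C)(C)CCC[C@]12C.OC[C@@H]1[C@H](CO[Si](C)(C)C(C)(C)C)C=C[C@@H]2C(C)(C)CCC[C@@]12C
F3 | step 8 | (S)-O-methylmandelate of the (5S,8S,9S,10S) alcohol | CO[C@H](C(=O)OC[C@H]1[C@@H](CO[Si](C)(C)C(C)(C)C)C=C[C@H]2C(C)(C)CCC[C@]12C)c3ccccc3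
F4 | step 8 | diastereomeric (S)-O-methylmandelate of the enantiomeric alcohol | CO[C@H](C(=O)OC[C@@H]1[C@H](CO[Si](C)(C)C(C)(C)C)C=C[C@@H]2C(C)(C)CCC[C@@]12C)c3ccccc3
F5 | step 8 | (5S,8S,9S,10S)-17-(tert-butyldimethylsilyloxy)drim-6-en-11-ol | OC[C@H]1[C@@H](CO[Si](C)(C)C(C)(C)C)C=C[C@H]2C(C)(C)CCC[C@]12C
F6 | step 10 | (11E)-17-(tert-butyldimethylsilyloxy)-14,15-dinorlabda-6,11-dien-13-one | CC(=O)/C=C/[C@H]1[C@@H](CO[Si](C)(C)C(C)(C)C)C=C[C@H]2C(C)(C)CCC[C@]12C
F7 | step 10 | 17-(tert-butyldimethylsilyloxy)-14,15-dinorlabd-6-en-13-one | CC(=O)CC[C@H]1[C@@H](CO[Si](C)(C)C(C)(C)C)C=C[C@H]2C(C)(C)CCC[C@]12C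
F8 | step 5 | (5E,7E)-9-(tert-butyldimethylsilyloxy)-4,4-dimethylnona-5,7-dien-1-ol | OCCCC(C)(C)/C=C/C=C/CO[Si](C)(C)C(C)(C)C
F9 | step 5 | tert-butyl{[(2E,4E)-9-iodo-6,6-dimethylnona-2,4-dien-1-yl]oxy}dimethylsilane | ICCCC(C)(C)/C=C/C=C/CO[Si](C)(C)C(C)(C)C
F10 | step 5 | tert-butyl{[(2E,4E)-6,6-dimethylundeca-2,4-dien-10-yn-1-yl]oxy}dimethylsilane | C#CCCCC(C)(C)/C=C/C=C/CO[Si](C)(C)C(C)(C)C
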